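**Retrosynthetic overview**

- Target 16 ← Stille prenylation at C5' of ring B ← bromotriphenol 14 ← BCl3 debenzylation ← tribenzyl bromoisoflavone 13.
- 13 ← Friedel–Crafts acylation forming C4–C4a and closing ring C (the pyranone) ← (Z)-3-aryloxy-2-arylacrylic acid 11. Rings A and B arrive preformed; ring C is the only ring made.
- 11 ← addition–elimination of 3,5-dibenzyloxyphenol 9 on enol tosylate 8 ← formylation of arylacetate 5 with methyl formate ← homovanillic acid 1 (esterify, brominate ortho to the hydroxyl, benzylate).
- Feature the plan rests on: ring A carries its three oxygens on C8a (O1), C5 and C7. The 3,5-dibenzyloxyphenyl ether that supplies ring A therefore has a mirror axis through C8a and C6, so C4a and C8 are the same carbon before closure and acylation at either gives the same 5,7-dioxygenated chromone.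

Key step: step 8

Remark: acrylate 10 and acid 11 are written as the Z isomers expected from Z tosylate 8 by substitution with retention; a share of E isomer would not change the plan, because the acidic key step is expected to convert it.

**Route**

Step 1
Reactants: 1 homovanillic acid
Product: 2 methyl 2-(4-hydroxy-3-methoxyphenyl)acetate (methyl homovanillate)
Conditions: MeOH, H2SO4 (cat.), reflux
Reagents that add atoms: methanol, CO
Why: Fischer esterification in excess methanol converts the acid to the methyl ester and leaves the phenol untouched.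

Step 2
Reactants: 2 methyl homovanillate
Product: 3 methyl 2-(3-bromo-4-hydroxy-5-methoxyphenyl)acetate
Conditions: NBS, iPr2NH (cat.), CH2Cl2, 0 °C
Reagents that add atoms: N-bromosuccinimide, O=C1CCC(=O)N1Br
Why: Electrophilic aromatic bromination; the position para to the hydroxyl is occupied by the side chain, so amine-mediated delivery of bromine from NBS should go to the free carbon ortho to the hydroxyl, the strongest donor on the ring, rather than para to the methoxy group.

Step 3
Reactants: 3 methyl 2-(3-bromo-4-hydroxy-5-methoxyphenyl)acetate; 4 benzyl bromide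
Product: 5 methyl 2-[4-(benzyloxy)-3-bromo-5-methoxyphenyl]acetate
Conditions: K2CO3, DMF, 50 °C
Reagents that add atoms: none
Why: Williamson ether synthesis of the phenoxide with benzyl bromide; carbonate is too weak a base to enolise the ester.

Step 4
Reactants: 5 methyl 2-[4-(benzyloxy)-3-bromo-5-methoxyphenyl]acetate; 6 methyl formate
Product: 7 methyl (Z)-2-[4-(benzyloxy)-3-bromo-5-methoxyphenyl]-3-hydroxyacrylate (enol form of the α-formyl ester)
Conditions: NaH, THF, 0 °C to rt; then aq. HCl
Reagents that add atoms: none
Why: Crossed Claisen condensation; the ester enolate attacks the non-enolisable formate, the product is drawn out as its stabilised sodium enolate and is set free on acidification as the hydrogen-bonded Z enol.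

Step 5
Reactants: 7 methyl (Z)-2-[4-(benzyloxy)-3-bromo-5-methoxyphenyl]-3-hydroxyacrylate
Product: 8 methyl (Z)-2-[4-(benzyloxy)-3-bromo-5-methoxyphenyl]-3-(tosyloxy)acrylate
Conditions: TsCl, TMEDA, LiCl, MeCN, 0 °C
Reagents that add atoms: p-toluenesulfonyl chloride, Cc1ccc(cc1)S(Cl)(=O)=O
Why: Stereoselective enol tosylation of a β-dicarbonyl compound; Li+ chelated between the enolate oxygen and the ester carbonyl holds the Z enolate, so the tosyloxy group should end up cis to the ester.

Step 6
Reactants: 8 methyl (Z)-2-[4-(benzyloxy)-3-bromo-5-methoxyphenyl]-3-(tosyloxy)acrylate; 9 3,5-dibenzyloxyphenol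
Product: 10 methyl (Z)-3-[3,5-bis(benzyloxy)phenoxy]-2-[4-(benzyloxy)-3-bromo-5-methoxyphenyl]acrylate
Conditions: K2CO3, DMF, rt
Reagents that add atoms: none
Why: Addition–elimination (nucleophilic vinylic substitution) of the phenoxide oxygen at the β-carbon of the tosyloxyacrylate; the ester-stabilised carbanion should expel the good nucleofuge tosylate quickly, so retention to the Z aryl enol ether is expected, and O-attack of the phenoxide is favoured under K2CO3 in DMF.

Step 7
Reactants: 10 methyl (Z)-3-[3,5-bis(benzyloxy)phenoxy]-2-[4-(benzyloxy)-3-bromo-5-methoxyphenyl]acrylate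
Product: 11 (Z)-3-[3,5-bis(benzyloxy)phenoxy]-2-[4-(benzyloxy)-3-bromo-5-methoxyphenyl]acrylic acid
Conditions: LiOH·H2O, THF/MeOH/H2O, rt; then 1 M HCl, 0 °C
Reagents that add atoms: lithium hydroxide, [Li+].[OH-]
Why: Saponification by hydroxide attack at the acyl carbon, routine for 3-aryloxyacrylates; the benzyl ethers, the aryl bromide and the aryl enol ether should be inert to aqueous LiOH at room temperature.

Step 8
Reactants: 11 (Z)-3-[3,5-bis(benzyloxy)phenoxy]-2-[4-(benzyloxy)-3-bromo-5-methoxyphenyl]acrylic acid
Product: 13 5,7-bis(benzyloxy)-3-[4-(benzyloxy)-3-bromo-5-methoxyphenyl]chromen-4-one, via mixed trifluoroacetic anhydride 12 (not isolated)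
Conditions: (CF3CO)2O, CH2Cl2, 0 °C to rt
Reagents that add atoms: none
Why: (CF3CO)2O converts acid 11 into mixed anhydride 12, whose acyl carbon (as such or after loss of trifluoroacetate to the acylium ion) is attacked by the ring A carbon ortho to the ether oxygen, and loss of the proton from the arenium ion forms C4–C4a and the pyranone. The closest known reaction type is the intramolecular Friedel–Crafts acylation of 3-aryloxyacrylic acids to chromones, commonly run in polyphosphoric acid or P2O5/MeSO3H, combined with the known use of mixed trifluoroacetic anhydrides to acylate activated arenes. Ring C closes as a six-membered ring by 6-exo-trig attack of the arene on the acyl carbon, which the Z alkene holds next to the aryloxy group. No stereocenter is formed. The step needs site selectivity on ring A, secured by the symmetry of the 3,5-dibenzyloxyphenoxy ring (both ortho carbons identical, the para carbon out of reach), and it needs the benzyl ethers to survive, which mild anhydride activation allows because the attacking carbon has oxygen donors at both ortho positions and at the para position. Any E isomer in 11 should equilibrate under the CF3CO2H set free, since protonation at the aryl-bearing carbon of the donor–acceptor alkene gives an oxocarbenium ion that can rotate, and only the Z form is drained by ring closure.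

Step 9
Reactants: 13 5,7-bis(benzyloxy)-3-[4-(benzyloxy)-3-bromo-5-methoxyphenyl]chromen-4-one
Product: 14 3-(3-bromo-4-hydroxy-5-methoxyphenyl)-5,7-dihydroxychromen-4-one
Conditions: BCl3, C6HMe5, CH2Cl2, −78 °C; then MeOH
Reagents that add atoms: none
Why: Lewis acid debenzylation; BCl3 activates each benzyl ether and pentamethylbenzene traps the benzyl cation by Friedel–Crafts benzylation, which at −78 °C should spare the aryl methyl ether, the aryl bromide and the chromone and prevent C-benzylation of ring A.

Step 10
Reactants: 14 3-(3-bromo-4-hydroxy-5-methoxyphenyl)-5,7-dihydroxychromen-4-one; 15 tributyl(3-methylbut-2-en-1-yl)stannane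
Product: 16 2'-deoxypiscerythrone, 5,7-dihydroxy-3-[4-hydroxy-3-methoxy-5-(3-methylbut-2-en-1-yl)phenyl]chromen-4-one
Conditions: Pd(PPh3)4 (cat.), DMF, 90 °C
Reagents that add atoms: none
Why: Stille cross-coupling; oxidative addition of zerovalent palladium into the aryl C–Br bond, transmetalation of the allylic stannane and reductive elimination at the less hindered primary carbon should give the linear prenyl group under neutral conditions that the free phenols and the acid-sensitive ortho-prenylphenol tolerate.

**Compound list**

1 | homovanillic acid | COc1cc(CC(=O)O)ccc1O | starting material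
2 | methyl 2-(4-hydroxy-3-methoxyphenyl)acetate | COC(=O)Cc1ccc(O)c(OC)c1 | intermediate
3 | methyl 2-(3-bromo-4-hydroxy-5-methoxyphenyl)acetate | COC(=O)Cc1cc(Br)c(O)c(OC)c1 | intermediate
4 | benzyl bromide | BrCc1ccccc1 | starting material
5 | methyl 2-[4-(benzyloxy)-3-bromo-5-methoxyphenyl]acetate | COC(=O)Cc1cc(Br)c(OCc2ccccc2)c(OC)c1 | intermediate
6 | methyl formate | COC=O | starting material
7 | methyl (Z)-2-[4-(benzyloxy)-3-bromo-5-methoxyphenyl]-3-hydroxyacrylate | COC(=O)/C(=C\O)c1cc(Br)c(OCc2ccccc2)c(OC)c1 | intermediate
8 | methyl (Z)-2-[4-(benzyloxy)-3-bromo-5-methoxyphenyl]-3-(tosyloxy)acrylate | COC(=O)/C(=C\OS(=O)(=O)c1ccc(C)cc1)c1cc(Br)c(OCc2ccccc2)c(OC)c1 | intermediate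
9 | 3,5-dibenzyloxyphenol | Oc1cc(OCc2ccccc2)cc(OCc2ccccc2)c1 | starting material
10 | methyl (Z)-3-[3,5-bis(benzyloxy)phenoxy]-2-[4-(benzyloxy)-3-bromo-5-methoxyphenyl]acrylate | COC(=O)/C(=C\Oc1cc(OCc2ccccc2)cc(OCc2ccccc2)c1)c1cc(Br)c(OCc2ccccc2)c(OC)c1 | intermediate
11 | (Z)-3-[3,5-bis(benzyloxy)phenoxy]-2-[4-(benzyloxy)-3-bromo-5-methoxyphenyl]acrylic acid | OC(=O)/C(=C\Oc1cc(OCc2ccccc2)cc(OCc2ccccc2)c1)c1cc(Br)c(OCc2ccccc2)c(OC)c1 | intermediate
12 | (Z)-3-[3,5-bis(benzyloxy)phenoxy]-2-[4-(benzyloxy)-3-bromo-5-methoxyphenyl]acrylic trifluoroacetic anhydride | O=C(OC(=O)C(F)(F)F)/C(=C\Oc1cc(OCc2ccccc2)cc(OCc2ccccc2)c1)c1cc(Br)c(OCc2ccccc2)c(OC)c1 | intermediate (not isolated)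
13 | 5,7-bis(benzyloxy)-3-[4-(benzyloxy)-3-bromo-5-methoxyphenyl]chromen-4-one | COc1cc(-c2coc3cc(OCc4ccccc4)cc(OCc4ccccc4)c3c2=O)cc(Br)c1OCc1ccccc1 | intermediate
14 | 3-(3-bromo-4-hydroxy-5-methoxyphenyl)-5,7-dihydroxychromen-4-one | COc1cc(-c2coc3cc(O)cc(O)c3c2=O)cc(Br)c1O | intermediate
15 | tributyl(3-methylbut-2-en-1-yl)stannane | CCCC[Sn](CCCC)(CCCC)CC=C(C)C | starting material
16 | 2'-deoxypiscerythrone | COc1cc(-c2coc3cc(O)cc(O)c3c2=O)cc(CC=C(C)C)c1O | target

**Totals**

Total step count: 10. Longest linear sequence: 10 steps (1 to 16).

**Steps most likely to fail**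

1. Step 8. The acyl carbon of 12 is deactivated by the enol ether donor and may not attack ring A. Trifluoroacetylation of ring A could then compete, and a more acidic medium would risk loss or migration of benzyl groups. Fallback: the deoxybenzoin route, which closes ring C at O1–C2 and C2–C3 instead and needs no benzyl groups. It sets out from 3 and rejoins at 14. Saponification of 3 (LiOH, THF/H2O) would give 2-(3-bromo-4-hydroxy-5-methoxyphenyl)acetic acid F1. Friedel–Crafts acylation of phloroglucinol with F1 in BF3·OEt2 at 80 °C would give 2-(3-bromo-4-hydroxy-5-methoxyphenyl)-1-(2,4,6-trihydroxyphenyl)ethan-1-one F2. One-carbon insertion and ring closure with DMF and MsCl in the same BF3·OEt2 medium would give 14, and the route continues with step 10.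

2. Step 10. The prenyl group may be transferred through its tertiary carbon, giving the 1,1-dimethylallyl isomer, and oxidative addition into the electron-rich ortho-bromophenol may be slow enough for protodebromination to compete. Fallback: a two-step prenylation without an ambident allyl partner, setting out from 14 and ending at 16. Stille coupling of 14 with allyltributylstannane (Pd(PPh3)4, DMF, 90 °C) would give 3-(3-allyl-4-hydroxy-5-methoxyphenyl)-5,7-dihydroxychromen-4-one F3. Cross-metathesis of F3 with 2-methyl-2-butene as co-solvent and the second-generation Grubbs catalyst (H2IMes)(PCy3)Cl2Ru=CHPh would convert the allyl into the prenyl group and give 16.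

3. Step 6. The phenoxide may attack the sulfonyl sulfur instead of the β-carbon, transferring the tosyl group to 9 and returning the enolate of 7; attack through a ring carbon of the ambident phenoxide is a second possible diversion. Fallback: replace the sulfonate by a leaving group with no second electrophilic site, setting out from 7 and rejoining at 10. Treatment of 7 with oxalyl chloride and DMF in CH2Cl2 would give methyl (Z)-2-[4-(benzyloxy)-3-bromo-5-methoxyphenyl]-3-chloroacrylate F4 (either alkene isomer would serve). Addition–elimination of 9 on F4 with K2CO3 in DMF would give 10.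

**Further compounds**

F1 | step 8 | 2-(3-bromo-4-hydroxy-5-methoxyphenyl)acetic acid | COc1cc(CC(=O)O)cc(Br)c1O
F2 | step 8 | 2-(3-bromo-4-hydroxy-5-methoxyphenyl)-1-(2,4,6-trihydroxyphenyl)ethan-1-one | COc1cc(CC(=O)c2c(O)cc(O)cc2O)cc(Br)c1O
F3 | step 10 | 3-(3-allyl-4-hydroxy-5-methoxyphenyl)-5,7-dihydroxychromen-4-one | COc1cc(-c2coc3cc(O)cc(O)c3c2=O)cc(CC=C)c1O
F4 | step 6 | methyl (Z)-2-[4-(benzyloxy)-3-bromo-5-methoxyphenyl]-3-chloroacrylate | COC(=O)/C(=C\Cl)c1cc(Br)c(OCc2ccccc2)c(OC)c1
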